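**Retrosynthetic overview**
- Key disconnection: the ring–chain bond C3–C1'. The target is cut into the C3 phenyliodonium ylide of 2-hydroxy-5-methoxy-1,4-benzoquinone and B-pentadecyl-9-BBN (from 1-pentadecene), joined last by a new Pd-catalysed C(sp2)–C(sp3) coupling.
- The ylide comes from 2-hydroxy-5-methoxy-1,4-benzoquinone and PhI(OAc)2. C3 is the only 1,3-dicarbonyl-type carbon, so the site of the later C–C bond is fixed there.
- 2-Hydroxy-5-methoxy-1,4-benzoquinone comes from mono-saponification of 2,5-dimethoxy-1,4-benzoquinone, itself from double O-methylation of 2,5-dihydroxy-1,4-benzoquinone.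
- Rings: the single six-membered ring is bought intact; no ring is formed in the route.

Assumption: the target has no stereocentre and no stereogenic double bond (it is achiral), so no stereocontrol is needed; the side chain is the unbranched C15 (pentadecyl) chain of the SMILES.

**Route**

Step 1
Reactants: 1 2,5-dihydroxy-1,4-benzoquinone
Product: 2 2,5-dimethoxy-1,4-benzoquinone
Conditions: MeOH, H2SO4 (cat.), reflux, 6 h; product filtered from the cooled mixture
Reagents that add atoms: methanol, CO
Why: Fischer-type acid-catalysed etherification of a vinylogous carboxylic acid (MeOH adds to the protonated enone carbon, water leaves) runs to the bis-ether because the sparingly soluble product crystallises out; no stereocentre is created.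

Step 2
Reactants: 2 2,5-dimethoxy-1,4-benzoquinone
Product: 4 2-hydroxy-5-methoxy-1,4-benzoquinone, via sodium enolate 3 (not isolated)
Conditions: NaOH (1.05 equiv, 1 M aq), THF/H2O, 0 °C to rt; then 1 M HCl to pH 1
Reagents that add atoms: sodium hydroxide, [Na+].[OH-]
Why: Saponification of a vinylogous ester by addition–elimination of hydroxide at C2 expels methoxide, and the delocalised monoanion 3 repels a second hydroxide so the reaction stops at the mono-ether, which HCl protonates to 4; no stereocentre is created.

Step 3
Reactants: 4 2-hydroxy-5-methoxy-1,4-benzoquinone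
Product: 5 phenyliodonium ylide 4-methoxy-3,6-dioxo-2-(phenyliodonio)cyclohexa-1,4-dien-1-olate
Conditions: PhI(OAc)2 (1.05 equiv), CH2Cl2, 0 °C to rt, 2 h, dark; precipitate with Et2O, store cold
Reagents that add atoms: (diacetoxyiodo)benzene, CC(=O)OI(OC(C)=O)c1ccccc1
Why: Iodonium ylide formation: the enol of 4 displaces acetate on trivalent iodine and loses AcOH, and only C3 (between the C2 oxygen and the C4 carbonyl, a cyclic 1,3-dicarbonyl carbon) can carry the stabilised ylide.

Step 4
Reactants: 5 phenyliodonium ylide 4-methoxy-3,6-dioxo-2-(phenyliodonio)cyclohexa-1,4-dien-1-olate; 6 1-pentadecene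
Product: 9 2-hydroxy-5-methoxy-3-pentadecyl-1,4-benzoquinone, via B-pentadecyl-9-BBN 7 (not isolated), via potassium enolate 8 (not isolated)
Conditions: 6 (1.6 equiv), 9-BBN-H (1.5 equiv), THF, 0 °C to rt, 4 h; then 5 (1.0 equiv), PdCl2(dppf) (5 mol %), K3PO4 (3 M aq, 3 equiv), degassed THF/DMF, rt, dark, 12 h; then 1 M HCl, work-up in air
Reagents that add atoms: none
Why: Proposed new method: a palladium-catalysed B-alkyl Suzuki–Miyaura coupling at the ylidic carbon of a hydroxyquinone aryliodonium ylide — anti-Markovnikov hydroboration of 6 gives 7, zerovalent palladium inserts into the C3–I bond of 5 (iodobenzene is an exceptional leaving group, so this outpaces any reaction of the PhI released) to give a C3-bound quinonyl complex of divalent palladium, the base-activated borate from 7 transfers its primary alkyl group, and the wide-bite-angle dppf ligand lets C(sp2)–C(sp3) reductive elimination outrun β-hydride elimination, so the chain is attached only where iodine sat and no stereocentre arises; a palladium-free 1,2-boronate shift with loss of PhI would converge on the same product; the closest known reaction types are the palladium-catalysed Stille-type coupling of hydroxyquinone phenyliodonium ylides with aryl- and alkenylstannanes and the B-alkyl Suzuki–Miyaura coupling of aryl or alkenyl halides.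

**Compound list**

1 | 2,5-dihydroxy-1,4-benzoquinone | O=C1C=C(O)C(=O)C=C1O | starting material
2 | 2,5-dimethoxy-1,4-benzoquinone | COC1=CC(=O)C(OC)=CC1=O | intermediate
3 | sodium 4-methoxy-3,6-dioxocyclohexa-1,4-dien-1-olate (sodium salt of 4, formed in the flask) | COC1=CC(=O)C([O-])=CC1=O.[Na+] | intermediate
4 | 2-hydroxy-5-methoxy-1,4-benzoquinone | COC1=CC(=O)C(O)=CC1=O | intermediate
5 | 4-methoxy-3,6-dioxo-2-(phenyliodonio)cyclohexa-1,4-dien-1-olate (zwitterionic phenyliodonium ylide at C3 of 4) | COC1=CC(=O)C([O-])=C([I+]c2ccccc2)C1=O | intermediate
6 | 1-pentadecene | CCCCCCCCCCCCCC=C | starting material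
7 | 9-pentadecyl-9-borabicyclo[3.3.1]nonane (B-pentadecyl-9-BBN, formed in the flask) | CCCCCCCCCCCCCCCB1C2CCCC1CCC2 | intermediate
8 | potassium 4-methoxy-3,6-dioxo-2-pentadecylcyclohexa-1,4-dien-1-olate (potassium salt of 9, formed in the flask) | CCCCCCCCCCCCCCCC1=C([O-])C(=O)C=C(OC)C1=O.[K+] | intermediate
9 | 2-hydroxy-5-methoxy-3-pentadecyl-1,4-benzoquinone (achiral) | CCCCCCCCCCCCCCCC1=C(O)C(=O)C=C(OC)C1=O | target

**Totals**

Total step count: 4. Longest linear sequence: 4 steps (1 to 2 to 4 to 5 to 9); 6 enters in step 4.

**Three steps most likely to fail**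

Step 4 (the proposed new coupling). The risks are thermal ring contraction of 5 before coupling, β-hydride elimination returning 4, radical side reactions of the alkylborane at C6, and phenyl instead of quinonyl transfer. The fallback uses known chemistry, sets out from 4 and comes back to the route at 9. It is an organocatalytic three-component reductive alkylation, a known reaction type for 2-hydroxy-1,4-quinones and cyclic 1,3-diones. Compound 4, pentadecanal and Hantzsch ester (diethyl 2,6-dimethyl-1,4-dihydropyridine-3,5-dicarboxylate) are stirred with L-proline (20 mol %) in CH2Cl2 at rt. Knoevenagel condensation at the nucleophilic C3 gives the alkylidene trione 5-methoxy-3-pentadecylidenecyclohex-5-ene-1,2,4-trione F1 (geometry irrelevant). The dihydropyridine reduces F1 in the same flask by conjugate hydride transfer to give 9. Regiochemistry is again inherent, because only C3 is an enolisable 1,3-dicarbonyl carbon.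

Step 3 (ylide formation). The ylide may fail to precipitate cleanly or may lose iodobenzene (carbene/ring-contraction pathway) during isolation. The fallback sets out from 4, comes back at 9, and builds the chain without hypervalent iodine.
- Tsuji–Trost C-allylation of 4 with allyl methyl carbonate and Pd(PPh3)4 (cat.) in THF at rt gives 2-hydroxy-5-methoxy-3-(prop-2-en-1-yl)-1,4-benzoquinone F2.
- Cross-metathesis of F2 with excess 1-tetradecene, using the second-generation Grubbs catalyst RuCl2(=CHPh)(PCy3)(H2IMes) in CH2Cl2 at 40 °C, gives 2-hydroxy-5-methoxy-3-[(E)-pentadec-2-en-1-yl]-1,4-benzoquinone F3. The E/Z ratio is irrelevant.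
- Hydrogenation (H2, Pd/C, EtOAc, rt) saturates the chain and reduces the quinone to 5-methoxy-3-pentadecylbenzene-1,2,4-triol F4, which is re-oxidised to 9 by stirring the filtered solution in air.

Step 2 (mono-saponification). The heterogeneous hydrolysis may be sluggish or overshoot to 1; recovered 1 can be returned to step 1. The fallback sets out from 1, comes back at 9, and reverses the order of events: C-alkylate the symmetric quinone first, differentiate the two oxygens last.
- Silver-catalysed decarboxylative radical alkylation of 1 (Jacobsen–Torssell type; hexadecanoic acid, AgNO3 (cat.), (NH4)2S2O8, MeCN/H2O, 70 °C) gives 2,5-dihydroxy-3-pentadecyl-1,4-benzoquinone F5. The pentadecyl radical can add to either of the two equivalent ring CH positions, so there is no regiochemical question.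
- Brief acid-catalysed etherification (MeOH, H2SO4 (cat.), rt to 40 °C, monitored) then methylates only the unhindered 5-OH. The 2-OH flanked by the pentadecyl chain reacts far more slowly, and its ether would be twisted out of conjugation. This gives 9, whose regiochemistry should be confirmed by HMBC/NOE.

**Further compounds**

F1 | step 4 | 5-methoxy-3-pentadecylidenecyclohex-5-ene-1,2,4-trione | CCCCCCCCCCCCCCC=C1C(=O)C(=O)C=C(OC)C1=O
F2 | step 3 | 2-hydroxy-5-methoxy-3-(prop-2-en-1-yl)-1,4-benzoquinone | C=CCC1=C(O)C(=O)C=C(OC)C1=O
F3 | step 3 | 2-hydroxy-5-methoxy-3-[(E)-pentadec-2-en-1-yl]-1,4-benzoquinone | CCCCCCCCCCCC/C=C/CC1=C(O)C(=O)C=C(OC)C1=O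
F4 | step 3 | 5-methoxy-3-pentadecylbenzene-1,2,4-triol | CCCCCCCCCCCCCCCc1c(O)c(O)cc(OC)c1O
F5 | step 2 | 2,5-dihydroxy-3-pentadecyl-1,4-benzoquinone | CCCCCCCCCCCCCCCC1=C(O)C(=O)C=C(O)C1=O
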